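**Retrosynthetic overview**
1. The enal is made last: C1'(=CH2)–CHO comes from a C2–CH2–CHO aldehyde by Mannich methylenation, and that aldehyde from a C2-allyl group by alkene cleavage; the angelate and the C3 acetate are late acylations.
2. The cis C2/C3 pair comes from a 2-allylbenzofuran-3(2H)-one by transfer hydrogenation under dynamic kinetic resolution.
3. Feature the strategy rests on: C2 of the dihydrofuran ring is bonded at once to ring oxygen O1, to C3 (a carbonyl carbon at the ketone stage) and to C1' of a three-carbon chain. That is the pattern left by a ketocarbene carbon that has taken up an allyl ether oxygen and then its allyl group, so O1–C2 and C2–C1' are disconnected together to an ortho-allyloxyaryl diazomethyl ketone (oxonium ylide, then [2,3] shift).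
4. Ring order: the benzene ring is bought as methyl 5-acetylsalicylate; the furanone ring is the only ring formed, in the key step. The phenol is allylated before the acetyl group is reduced, so the (R)-carbinol is never generated on a free para-hydroxyaryl system.

Key step: step 6

Assumption: the diimine is taken as whichever antipode favours 2R in step 6, and the route does not depend on this choice because C2 is equilibrated and fixed in step 7.

**Route**

Step 1
Reactants: 1 methyl 5-acetylsalicylate; 2 allyl bromide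
Product: 3 methyl 5-acetyl-2-(allyloxy)benzoate
Conditions: K2CO3, DMF, 50 °C
Reagents that add atoms: none
Why: Williamson O-alkylation of the phenoxide with a reactive allylic bromide leaves ester and ketone untouched, and capping the phenol first avoids a later reduction on a para-hydroxyaryl ketone whose carbinol would be prone to quinone methide formation.

Step 2
Reactants: 3 methyl 5-acetyl-2-(allyloxy)benzoate
Product: 4 methyl 2-(allyloxy)-5-[(1R)-1-hydroxyethyl]benzoate
Conditions: RuCl(p-cymene)[(R,R)-TsDPEN] (1 mol%), HCO2H/Et3N 5:2, 30 °C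
Reagents that add atoms: none
Why: Noyori–Ikariya asymmetric transfer hydrogenation of an aryl methyl ketone, in which the (R,R)-TsDPEN ruthenium hydride delivers hydride to the face that gives the (R)-1-arylethanol, while the coordinatively saturated hydride does not engage the allyl ether or the ester.

Step 3
Reactants: 4 methyl 2-(allyloxy)-5-[(1R)-1-hydroxyethyl]benzoate
Product: 5 methyl 2-(allyloxy)-5-[(1R)-1-(tert-butyldimethylsilyloxy)ethyl]benzoate
Conditions: TBSCl, imidazole, DMF, rt
Reagents that add atoms: tert-butyldimethylsilyl chloride, CC(C)(C)[Si](C)(C)Cl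
Why: Standard silylation of a secondary alcohol, giving an ether that should survive saponification, carbene chemistry and the second transfer hydrogenation without touching the stereocentre.

Step 4
Reactants: 5 methyl 2-(allyloxy)-5-[(1R)-1-(tert-butyldimethylsilyloxy)ethyl]benzoate
Product: 6 2-(allyloxy)-5-[(1R)-1-(tert-butyldimethylsilyloxy)ethyl]benzoic acid
Conditions: LiOH·H2O, THF/MeOH/H2O, 40 °C; then 1 M HCl to pH 4, 0 °C
Reagents that add atoms: lithium hydroxide, [Li+].[OH-]
Why: Ester saponification by acyl–oxygen cleavage, to which the secondary silyl ether and the allyl ether are stable, with a brief cold acidification that should spare the para-alkoxybenzylic silyl ether.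

Step 5
Reactants: 6 2-(allyloxy)-5-[(1R)-1-(tert-butyldimethylsilyloxy)ethyl]benzoic acid; 7 trimethylsilyldiazomethane
Product: 9 1-{2-(allyloxy)-5-[(1R)-1-(tert-butyldimethylsilyloxy)ethyl]phenyl}-2-diazoethan-1-one, via isobutyl carbonic mixed anhydride 8 (not isolated)
Conditions: i-BuOCOCl, N-methylmorpholine, THF, −15 °C; then 7, MeCN, 0 °C to rt
Reagents that add atoms: isobutyl chloroformate, CC(C)COC(Cl)=O (atoms kept only in 8)
Why: Acylation of a diazoalkane (first stage of an Arndt–Eistert sequence), in which the acid is activated as a mixed carbonic anhydride under neutral conditions that spare the benzylic silyl ether, trimethylsilyldiazomethane attacks the aroyl carbonyl, and the expelled carbonate removes the silyl group to leave the terminal diazoketone.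

Step 6
Reactants: 9 1-{2-(allyloxy)-5-[(1R)-1-(tert-butyldimethylsilyloxy)ethyl]phenyl}-2-diazoethan-1-one
Product: 11 (2R)-2-allyl-5-[(1R)-1-(tert-butyldimethylsilyloxy)ethyl]benzofuran-3(2H)-one, via allyloxonium ylide 10 (not isolated)
Conditions: Cu(MeCN)4PF6 (2 mol%), trans-N,N'-bis(2,6-dichlorobenzylidene)cyclohexane-1,2-diamine (2.4 mol%, antipode favouring the 2R ketone), CH2Cl2, reflux, slow addition of 9
Reagents that add atoms: none
Why: The monovalent copper catalyst decomposes the diazoketone to an electrophilic ketocarbene whose carbon (the future C2) is captured by a lone pair of the allyl ether oxygen O1, and the allyloxonium ylide 10 then relaxes by a concerted, symmetry-allowed [2,3]-sigmatropic shift through a five-membered envelope in which the allyl terminus becomes C1' as the O1–allyl bond breaks. The closest known reaction type is exactly this copper- or dirhodium-catalysed oxonium ylide formation and [2,3]-rearrangement of 2-(allyloxy)aryl diazomethyl ketones to 2-allylbenzofuran-3(2H)-ones. The furanone ring closes in the ylide-forming event, a five-membered (5-exo-trig type) attack of O1 on the trigonal carbene carbon with the Cu=C bond outside the ring, and the shift then forms C2–C1' without opening it. The C2 stereocentre is set during the shift from a copper-associated ylide inside the chiral diimine, which should enrich the (R) epimer only moderately; this is tolerated because C2 is re-equilibrated and fixed in step 7. The selectivities needed are ylide formation over cyclopropanation, C–H insertion and carbene dimerisation, and [2,3] over [1,2] shift: the ortho tether on the rigid arene makes O1 capture a fast five-membered closure, copper favours ylide chemistry, slow addition keeps the diazo concentration low, and the allyl group offers the low-barrier [2,3] path.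

Step 7
Reactants: 11 (2R)-2-allyl-5-[(1R)-1-(tert-butyldimethylsilyloxy)ethyl]benzofuran-3(2H)-one (with its C2 epimer)
Product: 12 (2R,3R)-2-allyl-5-[(1R)-1-(tert-butyldimethylsilyloxy)ethyl]-2,3-dihydrobenzofuran-3-ol (2,3-cis)
Conditions: RuCl(p-cymene)[(S,S)-TsDPEN] (2 mol%), HCO2H/Et3N 1:1, EtOAc, 30 °C
Reagents that add atoms: none
Why: Noyori–Ikariya transfer hydrogenation under dynamic kinetic resolution, in which C2–H (between the ketone and O1, with an aromatic 3-hydroxybenzofuran enol) epimerises quickly in the amine-rich medium, hydride adds anti to the allyl group to give the 2,3-cis alcohol, and the (S,S)-TsDPEN catalyst selects the (3R) carbinol by the usual aryl ketone model, which fixes C2 as R.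

Step 8
Reactants: 12 (2R,3R)-2-allyl-5-[(1R)-1-(tert-butyldimethylsilyloxy)ethyl]-2,3-dihydrobenzofuran-3-ol
Product: 13 (2R,3R)-2-allyl-5-[(1R)-1-(tert-butyldimethylsilyloxy)ethyl]-2,3-dihydrobenzofuran-3-yl acetate
Conditions: Ac2O, pyridine, DMAP (cat.), CH2Cl2, 0 °C to rt
Reagents that add atoms: acetic anhydride, CC(=O)OC(C)=O
Why: DMAP-catalysed acylation of a secondary alcohol under basic conditions, which avoid ionisation of the ortho-alkoxybenzylic C3–O bond and touch no stereocentre.

Step 9
Reactants: 13 (2R,3R)-2-allyl-5-[(1R)-1-(tert-butyldimethylsilyloxy)ethyl]-2,3-dihydrobenzofuran-3-yl acetate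
Product: 14 (2R,3R)-2-allyl-5-[(1R)-1-hydroxyethyl]-2,3-dihydrobenzofuran-3-yl acetate
Conditions: Bu4NF, AcOH (1:1), THF, 0 °C to rt
Reagents that add atoms: none
Why: Fluoride-induced Si–O cleavage buffered with acetic acid, so that the acetate is neither cleaved nor eliminated and no strong acid is present to ionise the para-alkoxybenzylic carbinol.

Step 10
Reactants: 14 (2R,3R)-2-allyl-5-[(1R)-1-hydroxyethyl]-2,3-dihydrobenzofuran-3-yl acetate; 15 angelic acid
Product: 17 (1R)-1-[(2R,3R)-3-acetoxy-2-allyl-2,3-dihydrobenzofuran-5-yl]ethyl (Z)-2-methylbut-2-enoate, via angeloyl trichlorobenzoyl mixed anhydride 16 (not isolated)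
Conditions: 15, 2,4,6-Cl3C6H2COCl, Et3N, toluene, rt; then 14, toluene, 75 °C
Reagents that add atoms: 2,4,6-trichlorobenzoyl chloride, O=C(Cl)c1c(Cl)cc(Cl)cc1Cl (atoms kept only in 16)
Why: Yamaguchi-type esterification through the hindered aroyl mixed anhydride, run without a nucleophilic amine catalyst because that is the mode in which the (Z)-2-methylbut-2-enoyl group should not isomerise to the tiglate; the alcohol attacks the angeloyl carbonyl and the carbinol C–O bond is not broken, so (R) is retained.

Step 11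
Reactants: 17 (1R)-1-[(2R,3R)-3-acetoxy-2-allyl-2,3-dihydrobenzofuran-5-yl]ethyl (Z)-2-methylbut-2-enoate
Product: 19 (1R)-1-[(2R,3R)-3-acetoxy-2-(2-oxoethyl)-2,3-dihydrobenzofuran-5-yl]ethyl (Z)-2-methylbut-2-enoate, via vicinal diol 18 (not isolated)
Conditions: OsO4 (2 mol%), NaIO4, 2,6-lutidine, dioxane/H2O 3:1, rt
Reagents that add atoms: osmium tetroxide, O=[Os](=O)(=O)=O; sodium periodate, [Na+].[O-]I(=O)(=O)=O
Why: Lemieux–Johnson oxidation, in which OsO4 should dihydroxylate the electron-neutral monosubstituted alkene well before the electron-poor, hindered trisubstituted angelate alkene, NaIO4 cleaves the diol and re-oxidises osmium, and 2,6-lutidine keeps the medium near neutral for the β-aryloxy aldehyde.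

Step 12
Reactants: 19 (1R)-1-[(2R,3R)-3-acetoxy-2-(2-oxoethyl)-2,3-dihydrobenzofuran-5-yl]ethyl (Z)-2-methylbut-2-enoate
Product: 21 (1R)-1-[(2R,3R)-3-acetoxy-2-(3-oxoprop-1-en-2-yl)-2,3-dihydrobenzofuran-5-yl]ethyl (Z)-2-methylbut-2-enoate, via Mannich base 20 (not isolated)
Conditions: dimethylmethyleneiminium iodide, Et3N, CH2Cl2, 0 °C to rt
Reagents that add atoms: dimethylmethyleneiminium iodide, C=[N+](C)C.[I-]
Why: Mannich α-methylenation of an aldehyde with a preformed iminium salt (Eschenmoser methylenation), in which the enol of 19 adds at C1' and the β-amino aldehyde loses dimethylamine to give the 1,1-disubstituted enal; it is placed last so that the base-sensitive enal is carried through no further operation.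

**Compound list**
1 | methyl 5-acetylsalicylate | COC(=O)c1cc(C(C)=O)ccc1O | starting material
2 | allyl bromide | C=CCBr | starting material
3 | methyl 5-acetyl-2-(allyloxy)benzoate | C=CCOc1ccc(C(C)=O)cc1C(=O)OC | intermediate
4 | methyl 2-(allyloxy)-5-[(1R)-1-hydroxyethyl]benzoate | C=CCOc1ccc([C@@H](C)O)cc1C(=O)OC | intermediate
5 | methyl 2-(allyloxy)-5-[(1R)-1-(tert-butyldimethylsilyloxy)ethyl]benzoate | C=CCOc1ccc([C@@H](C)O[Si](C)(C)C(C)(C)C)cc1C(=O)OC | intermediate
6 | 2-(allyloxy)-5-[(1R)-1-(tert-butyldimethylsilyloxy)ethyl]benzoic acid | C=CCOc1ccc([C@@H](C)O[Si](C)(C)C(C)(C)C)cc1C(=O)O | intermediate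
7 | trimethylsilyldiazomethane | C[Si](C)(C)C=[N+]=[N-] | starting material
8 | 2-(allyloxy)-5-[(1R)-1-(tert-butyldimethylsilyloxy)ethyl]benzoic isobutyl carbonic anhydride | C=CCOc1ccc([C@@H](C)O[Si](C)(C)C(C)(C)C)cc1C(=O)OC(=O)OCC(C)C | intermediate (not isolated)
9 | 1-{2-(allyloxy)-5-[(1R)-1-(tert-butyldimethylsilyloxy)ethyl]phenyl}-2-diazoethan-1-one | C=CCOc1ccc([C@@H](C)O[Si](C)(C)C(C)(C)C)cc1C(=O)C=[N+]=[N-] | intermediate
10 | 1-allyl-5-[(1R)-1-(tert-butyldimethylsilyloxy)ethyl]-3-oxo-2,3-dihydrobenzofuran-1-ium-2-ide (oxonium ylide) | C=CC[O+]1c2ccc([C@@H](C)O[Si](C)(C)C(C)(C)C)cc2C(=O)[CH-]1 | intermediate (not isolated)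
11 | (2R)-2-allyl-5-[(1R)-1-(tert-butyldimethylsilyloxy)ethyl]benzofuran-3(2H)-one | C=CC[C@H]1Oc2ccc([C@@H](C)O[Si](C)(C)C(C)(C)C)cc2C1=O | intermediate
12 | (2R,3R)-2-allyl-5-[(1R)-1-(tert-butyldimethylsilyloxy)ethyl]-2,3-dihydrobenzofuran-3-ol | C=CC[C@H]1Oc2ccc([C@@H](C)O[Si](C)(C)C(C)(C)C)cc2[C@H]1O | intermediate
13 | (2R,3R)-2-allyl-5-[(1R)-1-(tert-butyldimethylsilyloxy)ethyl]-2,3-dihydrobenzofuran-3-yl acetate | C=CC[C@H]1Oc2ccc([C@@H](C)O[Si](C)(C)C(C)(C)C)cc2[C@H]1OC(C)=O | intermediate
14 | (2R,3R)-2-allyl-5-[(1R)-1-hydroxyethyl]-2,3-dihydrobenzofuran-3-yl acetate | C=CC[C@H]1Oc2ccc([C@@H](C)O)cc2[C@H]1OC(C)=O | intermediate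
15 | angelic acid, (Z)-2-methylbut-2-enoic acid | C/C=C(/C)C(=O)O | starting material
16 | (Z)-2-methylbut-2-enoic 2,4,6-trichlorobenzoic anhydride | C/C=C(/C)C(=O)OC(=O)c1c(Cl)cc(Cl)cc1Cl | intermediate (not isolated)
17 | (1R)-1-[(2R,3R)-3-acetoxy-2-allyl-2,3-dihydrobenzofuran-5-yl]ethyl (Z)-2-methylbut-2-enoate | C=CC[C@H]1Oc2ccc([C@@H](C)OC(=O)/C(C)=C\C)cc2[C@H]1OC(C)=O | intermediate
18 | (1R)-1-[(2R,3R)-3-acetoxy-2-(2,3-dihydroxypropyl)-2,3-dihydrobenzofuran-5-yl]ethyl (Z)-2-methylbut-2-enoate, both carbinol epimers | OCC(O)C[C@H]1Oc2ccc([C@@H](C)OC(=O)/C(C)=C\C)cc2[C@H]1OC(C)=O | intermediate (not isolated)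
19 | (1R)-1-[(2R,3R)-3-acetoxy-2-(2-oxoethyl)-2,3-dihydrobenzofuran-5-yl]ethyl (Z)-2-methylbut-2-enoate | O=CC[C@H]1Oc2ccc([C@@H](C)OC(=O)/C(C)=C\C)cc2[C@H]1OC(C)=O | intermediate
20 | (1R)-1-{(2R,3R)-3-acetoxy-2-[1-(dimethylamino)-3-oxopropan-2-yl]-2,3-dihydrobenzofuran-5-yl}ethyl (Z)-2-methylbut-2-enoate, both α-epimers | CN(C)CC(C=O)[C@H]1Oc2ccc([C@@H](C)OC(=O)/C(C)=C\C)cc2[C@H]1OC(C)=O | intermediate (not isolated)
21 | (1R)-1-[(2R,3R)-3-acetoxy-2-(3-oxoprop-1-en-2-yl)-2,3-dihydrobenzofuran-5-yl]ethyl (Z)-2-methylbut-2-enoate | C=C(C=O)[C@H]1Oc2ccc([C@@H](C)OC(=O)/C(C)=C\C)cc2[C@H]1OC(C)=O | target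

**Step count**
Total: 12 steps. Longest linear sequence: 12 steps, from 1 to 21.

**Steps most likely to fail**

Step 12. Enolisation of the β-aryloxy aldehyde under triethylamine can expel the O1 phenoxide (retro-oxa-Michael ring opening with unselective reclosure, which would scramble C2). In addition, the C2–H of the product, vinylogous to the aldehyde, can start loss of acetic acid across C2–C3 to an aromatic benzofuran. The fallback sets out from 19 and returns at 21, and separates enol formation, C–C bond formation and elimination so that no free amine base meets the enolisable aldehyde or the enal. Compound 19 is converted with t-BuMe2SiOTf and Et3N in CH2Cl2 at −78 °C into the silyl enol ether (1R)-1-{(2R,3R)-3-acetoxy-2-[2-(tert-butyldimethylsilyloxy)vinyl]-2,3-dihydrobenzofuran-5-yl}ethyl (Z)-2-methylbut-2-enoate F1. F1 is treated with dimethylmethyleneiminium iodide in CH2Cl2 without added base (Mukaiyama–Mannich reaction) to give Mannich base 20, now isolated. Compound 20 is oxidised with mCPBA at −20 °C to the amine N-oxide (1R)-1-{(2R,3R)-3-acetoxy-2-[1-(dimethyloxidoammonio)-3-oxopropan-2-yl]-2,3-dihydrobenzofuran-5-yl}ethyl (Z)-2-methylbut-2-enoate F2, which should undergo thermal syn (Cope) elimination on warming to room temperature to give 21.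

Step 7. Epimerisation at C2 may be slower than reduction of the mismatched epimer, which would erode the diastereomeric purity, and the ortho-alkoxybenzylic alcohol may lose water to a benzofuran in the formic acid medium. The fallback sets out from 11 and returns at 12, and replaces dynamic resolution by relative control followed by enzymatic sorting. Luche reduction (NaBH4, CeCl3·7H2O, MeOH, −40 °C) should add hydride anti to the allyl group in both C2 epimers and give the cis alcohols 12 and (2S,3S)-2-allyl-5-[(1R)-1-(tert-butyldimethylsilyloxy)ethyl]-2,3-dihydrobenzofuran-3-ol F3. Lipase from Burkholderia cepacia with vinyl acetate in t-BuOMe at 30 °C should, by the empirical size rule for benzo-fused cyclic carbinols, acylate the (3S) carbinol to (2S,3S)-2-allyl-5-[(1R)-1-(tert-butyldimethylsilyloxy)ethyl]-2,3-dihydrobenzofuran-3-yl acetate F4. Alcohol 12 is left unreacted, separated by chromatography and carried into step 8.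

Step 11. Osmylation may not discriminate sufficiently between the terminal alkene and the angelate C=C, so that the ester side chain is cleaved as well. The fallback sets out from 13 and returns at 21, and cleaves the alkene before any angelate is present. Compound 13 is treated with OsO4 (cat.), NaIO4 and 2,6-lutidine in dioxane/H2O to give, through (2R,3R)-5-[(1R)-1-(tert-butyldimethylsilyloxy)ethyl]-2-(2,3-dihydroxypropyl)-2,3-dihydrobenzofuran-3-yl acetate F5, the aldehyde (2R,3R)-5-[(1R)-1-(tert-butyldimethylsilyloxy)ethyl]-2-(2-oxoethyl)-2,3-dihydrobenzofuran-3-yl acetate F6. Methylenation with dimethylmethyleneiminium iodide and Et3N in CH2Cl2 proceeds through (2R,3R)-5-[(1R)-1-(tert-butyldimethylsilyloxy)ethyl]-2-[1-(dimethylamino)-3-oxopropan-2-yl]-2,3-dihydrobenzofuran-3-yl acetate F7 to the enal (2R,3R)-5-[(1R)-1-(tert-butyldimethylsilyloxy)ethyl]-2-(3-oxoprop-1-en-2-yl)-2,3-dihydrobenzofuran-3-yl acetate F8. HF·pyridine in THF/pyridine at 0 °C frees the carbinol to give (2R,3R)-5-[(1R)-1-hydroxyethyl]-2-(3-oxoprop-1-en-2-yl)-2,3-dihydrobenzofuran-3-yl acetate F9. F9 is acylated with mixed anhydride 16 (made from 15 as in step 10) in toluene at 40–60 °C to give 21. The price is that the enal is carried through two further operations.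

**Further compounds**
F1 | step 12 | (1R)-1-{(2R,3R)-3-acetoxy-2-[2-(tert-butyldimethylsilyloxy)vinyl]-2,3-dihydrobenzofuran-5-yl}ethyl (Z)-2-methylbut-2-enoate | CC(C)(C)[Si](C)(C)OC=C[C@H]1Oc2ccc([C@@H](C)OC(=O)/C(C)=C\C)cc2[C@H]1OC(C)=O
F2 | step 12 | (1R)-1-{(2R,3R)-3-acetoxy-2-[1-(dimethyloxidoammonio)-3-oxopropan-2-yl]-2,3-dihydrobenzofuran-5-yl}ethyl (Z)-2-methylbut-2-enoate | C[N+](C)([O-])CC(C=O)[C@H]1Oc2ccc([C@@H](C)OC(=O)/C(C)=C\C)cc2[C@H]1OC(C)=O
F3 | step 7 | (2S,3S)-2-allyl-5-[(1R)-1-(tert-butyldimethylsilyloxy)ethyl]-2,3-dihydrobenzofuran-3-ol | C=CC[C@@H]1Oc2ccc([C@@H](C)O[Si](C)(C)C(C)(C)C)cc2[C@@H]1O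
F4 | step 7 | (2S,3S)-2-allyl-5-[(1R)-1-(tert-butyldimethylsilyloxy)ethyl]-2,3-dihydrobenzofuran-3-yl acetate | C=CC[C@@H]1Oc2ccc([C@@H](C)O[Si](C)(C)C(C)(C)C)cc2[C@@H]1OC(C)=O
F5 | step 11 | (2R,3R)-5-[(1R)-1-(tert-butyldimethylsilyloxy)ethyl]-2-(2,3-dihydroxypropyl)-2,3-dihydrobenzofuran-3-yl acetate | OCC(O)C[C@H]1Oc2ccc([C@@H](C)O[Si](C)(C)C(C)(C)C)cc2[C@H]1OC(C)=O
F6 | step 11 | (2R,3R)-5-[(1R)-1-(tert-butyldimethylsilyloxy)ethyl]-2-(2-oxoethyl)-2,3-dihydrobenzofuran-3-yl acetate | O=CC[C@H]1Oc2ccc([C@@H](C)O[Si](C)(C)C(C)(C)C)cc2[C@H]1OC(C)=O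
F7 | step 11 | (2R,3R)-5-[(1R)-1-(tert-butyldimethylsilyloxy)ethyl]-2-[1-(dimethylamino)-3-oxopropan-2-yl]-2,3-dihydrobenzofuran-3-yl acetate | CN(C)CC(C=O)[C@H]1Oc2ccc([C@@H](C)O[Si](C)(C)C(C)(C)C)cc2[C@H]1OC(C)=O
F8 | step 11 | (2R,3R)-5-[(1R)-1-(tert-butyldimethylsilyloxy)ethyl]-2-(3-oxoprop-1-en-2-yl)-2,3-dihydrobenzofuran-3-yl acetate | C=C(C=O)[C@H]1Oc2ccc([C@@H](C)O[Si](C)(C)C(C)(C)C)cc2[C@H]1OC(C)=O
F9 | step 11 | (2R,3R)-5-[(1R)-1-hydroxyethyl]-2-(3-oxoprop-1-en-2-yl)-2,3-dihydrobenzofuran-3-yl acetate | C=C(C=O)[C@H]1Oc2ccc([C@@H](C)O)cc2[C@H]1OC(C)=O
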